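**Assumptions (one line each)**
- Quinolinone numbering is used throughout: C5 bears the 5-phenylpentyl chain, C8 the OMe; the target SMILES corresponds to (5S,8R), i.e. chain and 8-OMe cis.
- The facial sense in step 3 follows the standard diarylprolinol silyl ether shielding model; if the measured sense is opposite, the (S)-catalyst is used instead.

**Retrosynthetic overview**
1. The C7=C8 methyl enol ether of a 5,6-dihydroquinolin-4-one is reduced last, which sets C8 cis to the C5 chain with no later chance of epimerisation.
2. The N-methoxy-4-pyridone comes from the corresponding 4-pyranone by O→N exchange with methoxyamine.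
3. The pyranone comes from a 2-(methoxyacetyl)cyclohexenone by terminal acetylation (C2–C3 bond) and cyclodehydration (O1–C2 bond).
4. The carbocycle is made first, by an amine-catalysed asymmetric Michael/aldol condensation of an enal with symmetrical 1,5-dimethoxypentane-2,4-dione (C4a–C5 and C7–C8 bonds; sets C5).
5. Ring order: carbocycle → pyranone → pyridone; the enal and the diketone are each one step from achiral commercial materials.

**Route**

**Step 1**
Reactants: **1** (5-bromopentyl)benzene; **2** (E)-3-(dimethylamino)acrolein
Product: **3** (E)-8-phenyloct-2-enal
Conditions: Mg, THF, reflux; add to **2**, THF, −20 °C → rt; 2 M HCl, rt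
Reagents that add atoms: none beyond the two reactants
Why: Grignard addition to a vinylogous formamide followed by acidic hydrolysis and loss of Me2NH (formyl-vinylation) gives the E-enal; the enal is only released on workup, so there is no over-addition.

**Step 2**
Reactants: **4** methoxyacetone (1-methoxypropan-2-one); **5** methyl methoxyacetate
Product: **6** 1,5-dimethoxypentane-2,4-dione
Conditions: NaH (2.2 equiv), THF, 0 → 50 °C; AcOH quench
Reagents that add atoms: none beyond the two reactants
Why: Crossed Claisen condensation at the methyl group of **4**, driven by formation of the unsubstituted, more stable β-diketonate.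

**Step 3**
Reactants: **3**; **6** (1.5 equiv)
Product: **7** (5S)-2-methoxy-6-(methoxyacetyl)-5-(5-phenylpentyl)cyclohex-2-en-1-one (C6 epimers/enol tautomers; C6 becomes sp2 later)
Conditions: (R)-2-{bis[3,5-bis(trifluoromethyl)phenyl](trimethylsilyloxy)methyl}pyrrolidine (10 mol %), PhCO2H (10 mol %), toluene, 0 °C → rt; then p-TsOH·H2O (20 mol %), 60 °C
Reagents that add atoms: none
Why: Jørgensen-type iminium-catalysed Michael addition followed by intramolecular aldol condensation (Robinson-type [3+3]); the silyl ether group shields one face of the E-iminium so the diketone adds to the β-carbon from the open face, giving the (S) centre, and the symmetry of **6** makes the aldol arm unambiguous.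

**Step 4**
Reactants: **7**; **8** N-methoxy-N-methylacetamide
Product: **9** (5S)-3,8-dimethoxy-2-methyl-5-(5-phenylpentyl)-5,6-dihydro-4H-chromen-4-one
Conditions: LDA (2.3 equiv), THF, −78 → −20 °C; **8**, −78 → 0 °C; aq NH4Cl; then TFA, CH2Cl2, 0 °C → rt
Reagents that add atoms: **8** N-methoxy-N-methylacetamide, CC(=O)N(C)OC (acetyl unit)
Why: Harris-type 1,3-diketone dianion acylation at the terminal CH2OMe carbon, then acid cyclodehydration of the 1,3,5-triketone to the 4-pyranone; C5 carries no acidic hydrogen and is untouched.

**Step 5**
Reactants: **9**; **10** O-methylhydroxylamine hydrochloride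
Product: **11** (5S)-1,3,8-trimethoxy-2-methyl-5-(5-phenylpentyl)-5,6-dihydroquinolin-4(1H)-one
Conditions: MeONH2·HCl (5 equiv), pyridine, 80 °C, Ar
Reagents that add atoms: **10** O-methylhydroxylamine hydrochloride, CON.Cl (N–OMe)
Why: Pyranone-to-pyridone exchange (conjugate addition, ring opening, recyclisation with loss of water) by an α-effect amine; the enol ether and C5 are not involved.

**Step 6**
Reactants: **11**
Product: **12** Waltherione H, (5S,8R)-1,3,8-trimethoxy-2-methyl-5-(5-phenylpentyl)-5,6,7,8-tetrahydroquinolin-4(1H)-one
Conditions: Hantzsch ester (2 equiv), diphenyl phosphate (20 mol %), toluene, 4 Å MS, 60 °C, dark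
Reagents that add atoms: none (H only)
Why: Proposed new method: Brønsted acid-catalysed Hantzsch-ester transfer hydrogenation of a pyridone-conjugated enol ether — O-protonation of the 4-pyridone gives a 4-hydroxy-1-methoxypyridinium in which C7=C8(OMe) is a vinylogous iminium, hydride adds to C7, and the resulting exocyclic enol ether is protonated at C8 axially, anti to the C5 chain (held pseudoaxial by peri strain with C4=O), which places 8-OMe cis to the chain (8R); being metal-free it should spare the N–OMe bond that H2/Pd could cleave; closest known chemistry is phosphoric acid/Hantzsch ester transfer hydrogenation of quinolines and benzopyrylium ions and conjugate reduction–protonation of vinyl azaarenes.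

**Compound list**
1 | (5-bromopentyl)benzene | BrCCCCCc1ccccc1 | starting material
2 | (E)-3-(dimethylamino)acrolein | CN(C)/C=C/C=O | starting material
3 | (E)-8-phenyloct-2-enal | O=C/C=C/CCCCCc1ccccc1 | intermediate
4 | methoxyacetone | COCC(C)=O | starting material
5 | methyl methoxyacetate | COCC(=O)OC | starting material
6 | 1,5-dimethoxypentane-2,4-dione | COCC(=O)CC(=O)COC | intermediate
7 | (5S)-2-methoxy-6-(methoxyacetyl)-5-(5-phenylpentyl)cyclohex-2-en-1-one | COCC(=O)C1[C@@H](CCCCCc2ccccc2)CC=C(OC)C1=O | intermediate
8 | N-methoxy-N-methylacetamide | CC(=O)N(C)OC | starting material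
9 | (5S)-3,8-dimethoxy-2-methyl-5-(5-phenylpentyl)-5,6-dihydro-4H-chromen-4-one | COc1c(C)oc2c(c1=O)[C@@H](CCCCCc1ccccc1)CC=C2OC | intermediate
10 | O-methylhydroxylamine hydrochloride | CON.Cl | starting material
11 | (5S)-1,3,8-trimethoxy-2-methyl-5-(5-phenylpentyl)-5,6-dihydroquinolin-4(1H)-one | COc1c(C)n(OC)c2c(c1=O)[C@@H](CCCCCc1ccccc1)CC=C2OC | intermediate
12 | Waltherione H, (5S,8R)-1,3,8-trimethoxy-2-methyl-5-(5-phenylpentyl)-5,6,7,8-tetrahydroquinolin-4(1H)-one | COc1c(C)n(OC)c2c(c1=O)[C@@H](CCCCCc1ccccc1)CC[C@H]2OC | target

**Step count**
Total steps: 6. Longest linear sequence: 5 (1 → 3 → 7 → 9 → 11 → 12; step 2 is a one-step side branch).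

**Three steps most likely to fail, with fallbacks**
1. **Step 6 (proposed new reduction).** Hydride transfer may be slow or the C8 selectivity poor. Fallback (known chemistry, reagent-controlled): hydrolyse the enol ether of **11** to the C8 ketone with aqueous acid, reduce with (S)-Me-CBS/BH3·SMe2 to the (8R)-alcohol, then methylate with MeI/Ag2O.
2. **Step 5 (O→N exchange).** The fully substituted pyranone may react sluggishly with weakly nucleophilic MeONH2, or the enol ether may hydrolyse. Fallback: build the N–O bond in two stages — NH2OH·HCl/pyridine to the 1-hydroxy-4-pyridone, then O-methylation with MeI/K2CO3.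
3. **Step 3 (annulation with a 1,3-diketone donor).** The adduct may stall as the hemiacetal or 4H-pyran, or give lower ee than β-ketoester donors. Fallback: use commercial methyl 4-methoxyacetoacetate, the donor class with direct precedent, to get the ring β-ketoester; then form the pyranone by thermal acylketene generation and [4+2] capture with the enamine or silyl enol ether of methoxyacetone, rejoining the route at **9**.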